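**Plan**
- Retrosynthesis (drimane numbering): cut the C11–O aryl ether (umbelliferone), then C9=C11 back to a C9 ketone, then C3–C4 of ring A, then the two bonds from C10 to its methyl and to C1 (enolate alkylations).
- Forward: ring B is bought as (S)-carvone. C10 receives its methyl and a 3-oxopropyl chain (C1–C3), ring A is closed through C3–C4, C11 and the coumarin are attached, and C3 is oxidised last.
- Enabling feature: ring B (C5–C10, C7=C8, C12 on C8) is carvone atom for atom. The carvone ketone is C9 and its isopropenyl group is C4 with one of the two C4 methyls already in place, so a hydrogen atom added to the isopropenyl CH2 creates the gem-dimethyl group and a tertiary C4 radical that can close a six-membered ring onto the C3 aldehyde.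
- Stereochemistry: C5 is the carvone stereocentre; C10 arises by alkylation anti to the isopropenyl group; C9 by hydroboration anti to the axial C10 methyl; the C3 carbinol is transient.

Key step: step 4

Assumption: drimane numbering is used throughout (ring A = C1–C5 and C10, ring B = C5–C10, C11 = OCH2, C12 = methyl on C8); the C3 carbinol of 9–16 is drawn as the equatorial epimer, and either epimer or a mixture would converge in step 10.

Step 1
Reactants: 1 (S)-carvone; 2 iodomethane
Product: 4 6-methylcarvone (C6 epimer mixture), via lithium dienolate of carvone 3 (not isolated)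
Conditions: LiN(iPr)2, THF, −78 °C; then MeI, −78 → 0 °C
Reagents that add atoms: iodomethane (2), CI
Why: Kinetic α′-deprotonation of the enone gives the cross-conjugated dienolate 3, whose C-methylation (enolate alkylation) is routine for carvone; the configuration of the new methine does not matter because step 2 planarises it again.

Step 2
Reactants: 4 6-methylcarvone; 5 2-(2-bromoethyl)-1,3-dioxolane
Product: 7 6-[2-(1,3-dioxolan-2-yl)ethyl]-6-methylcarvone (chain anti to isopropenyl), via tetrasubstituted lithium enolate 6 (not isolated)
Conditions: LiN(iPr)2, THF, −78 → 0 °C; then 5, DMPU, nBu4NI (cat.), 0 °C → rt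
Reagents that add atoms: 2-(2-bromoethyl)-1,3-dioxolane (5), BrCCC1OCCO1
Why: Enolate alkylation in a dipolar medium with the bromide activated in situ as the iodide; the electrophile approaches the enolate face opposite the neighbouring isopropenyl group, so the new quaternary carbon (future C10) carries the chain anti and the methyl syn to isopropenyl.

Step 3
Reactants: 7 keto acetal
Product: 8 3-[(1R,6R)-1,3-dimethyl-2-oxo-6-(prop-1-en-2-yl)cyclohex-3-en-1-yl]propanal
Conditions: 1 M aq. HCl, THF, rt
Reagents that add atoms: water, O
Why: Acid-catalysed hydrolysis of the dioxolane (acetal deprotection) should free the aldehyde under conditions mild enough to leave the enone and the 1,1-disubstituted alkene untouched.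

Step 4
Reactants: 8 keto aldehyde
Product: 9 ent-3-hydroxy-11-nordrim-7-en-9-one (trans-fused, 3-OH equatorial)
Conditions: Fe(acac)3 (cat.), PhSiH3, EtOH, 60 °C, Ar
Reagents that add atoms: none
Why: Proposed new method: an iron hydride formed from Fe(acac)3, PhSiH3 and ethanol should transfer a hydrogen atom to the CH2 terminus of the electron-rich isopropenyl group (Markovnikov hydrogen-atom transfer) to give the tertiary C4 radical, which adds to the C3 formyl carbon, the resulting alkoxy radical being reduced by divalent iron and protonated by ethanol; the closest known reaction type is the iron-hydride hydrogen-atom-transfer cyclisation of alkene-tethered ketones to cycloalkanols, extended here to an aldehyde acceptor. Ring A closes in the 6-exo-trig mode through a chair transition state with both tethers on C5 and C10 equatorial, and since both ring-fusion centres are fixed beforehand only the trans-decalin with an axial C10 methyl can form. The single new stereocentre, C3, should form with oxygen pseudo-equatorial in that chair (hydroxyl cis to the C10 methyl), but its configuration is immaterial because step 10 oxidises it. The step needs hydrogen-atom transfer to the isopropenyl group and not to the C7=C8 enone, which the electron-poor character of the enone alkene secures, and it needs cyclisation to outrun reduction of the radical, which the unhindered electrophilic aldehyde held on the adjacent quaternary carbon favours. Attack of the C4 radical on the enone would give only strained small or bridged rings, so the enone should remain a spectator.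

Step 5
Reactants: 9 hydroxy enone
Product: 10 ent-3-(tert-butyldimethylsilyloxy)-11-nordrim-7-en-9-one
Conditions: TBSOTf, 2,6-lutidine, CH2Cl2, −78 → 0 °C
Reagents that add atoms: tert-butyldimethylsilyl trifluoromethanesulfonate, CC(C)(C)[Si](C)(C)OS(=O)(=O)C(F)(F)F
Why: Silyl ether protection of the hindered secondary alcohol with the silyl triflate and a non-nucleophilic base removes the free hydroxyl before the titanium, boron and Mitsunobu reagents are used.

Step 6
Reactants: 10 silyloxy enone
Product: 11 ent-3-(tert-butyldimethylsilyloxy)drima-7,9(11)-diene
Conditions: Cp2TiMe2, toluene, 70 °C, dark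
Reagents that add atoms: dimethyltitanocene Cp2TiMe2, C[Ti](C)(C1C=CC=C1)C1C=CC=C1
Why: Petasis methylenation: the titanium methylidene generated on heating converts the hindered, non-enolisable C9 ketone into the exocyclic C9=C11 alkene through an oxatitanacyclobutane, a reaction that tolerates the steric crowding next to the quaternary C10.

Step 7
Reactants: 11 diene
Product: 13 ent-3-(tert-butyldimethylsilyloxy)drim-7-en-11-ol, via C11 borabicyclononyl borane 12 (not isolated)
Conditions: 9-BBN, THF, 0 → 65 °C; then aq. NaOH, H2O2, 0 °C → rt
Reagents that add atoms: hydrogen peroxide, OO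
Why: Hydroboration–oxidation: the bulky borane places boron on the terminal C11 and hydrogen on C9 from the face opposite the axial C10 methyl (syn addition), setting C9 with H9 anti and CH2O syn to that methyl, while the trisubstituted C7=C8 bond is too hindered to react; alkaline peroxide then replaces boron by hydroxyl.

Step 8
Reactants: 13 primary alcohol; 14 umbelliferone
Product: 15 7-[ent-3-(tert-butyldimethylsilyloxy)drim-7-en-11-yloxy]coumarin
Conditions: PPh3, DIAD, THF, 0 °C → rt
Reagents that add atoms: umbelliferone (14), Oc1ccc2ccc(=O)oc2c1
Why: Mitsunobu etherification: the acidic 7-hydroxycoumarin displaces the oxyphosphonium of the primary C11 alcohol in an SN2 step that touches no stereocentre.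

Step 9
Reactants: 15 silyl-protected aryl ether
Product: 16 7-(ent-3-hydroxydrim-7-en-11-yloxy)coumarin
Conditions: HF·pyridine, THF, 0 °C → rt
Reagents that add atoms: none
Why: Fluoride-mediated desilylation under non-basic conditions should free the C3 alcohol while sparing the coumarin lactone, the aryl ether and the trisubstituted alkene.

Step 10
Reactants: 16 hydroxy aryl ether
Product: 17 target, 7-{[(1R,4aS,8aR)-2,5,5,8a-tetramethyl-6-oxo-1,4,4a,5,6,7,8,8a-octahydronaphthalen-1-yl]methoxy}-2H-chromen-2-one
Conditions: Dess–Martin periodinane, CH2Cl2, rt
Reagents that add atoms: none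
Why: Dess–Martin oxidation of the secondary alcohol gives the C3 ketone under neutral conditions, and no stereocentre can epimerise because C4 is quaternary and C5 is not adjacent to the new carbonyl.

**Compound list**
1 | (S)-(+)-carvone, (5S)-2-methyl-5-(prop-1-en-2-yl)cyclohex-2-en-1-one | CC1=CC[C@@H](CC1=O)C(C)=C | starting material
2 | iodomethane | CI | starting material
3 | kinetic lithium dienolate of carvone (O–Li on the former carbonyl carbon, new C=C to the former α′-CH2) | CC1=CC[C@H](C(C)=C)C=C1O[Li] | intermediate (not isolated)
4 | 6-methylcarvone, (5S)-2,6-dimethyl-5-(prop-1-en-2-yl)cyclohex-2-en-1-one, mixture of C6 epimers | CC1=CC[C@H](C(C)=C)C(C)C1=O | intermediate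
5 | 2-(2-bromoethyl)-1,3-dioxolane | BrCCC1OCCO1 | starting material
6 | tetrasubstituted lithium enolate of 4 | CC1=CC[C@H](C(C)=C)C(C)=C1O[Li] | intermediate (not isolated)
7 | (5R,6R)-6-[2-(1,3-dioxolan-2-yl)ethyl]-2,6-dimethyl-5-(prop-1-en-2-yl)cyclohex-2-en-1-one (chain anti, methyl syn to isopropenyl) | CC1=CC[C@H](C(C)=C)[C@@](C)(CCC2OCCO2)C1=O | intermediate
8 | 3-[(1R,6R)-1,3-dimethyl-2-oxo-6-(prop-1-en-2-yl)cyclohex-3-en-1-yl]propanal | CC1=CC[C@H](C(C)=C)[C@@](C)(CCC=O)C1=O | intermediate (key-step precursor)
9 | ent-3-hydroxy-11-nordrim-7-en-9-one (trans-decalin, C10 methyl anti to H5, 3-OH equatorial and cis to the C10 methyl) | CC1=CC[C@@H]2C(C)(C)[C@H](O)CC[C@@]2(C)C1=O | intermediate (key-step product)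
10 | ent-3-(tert-butyldimethylsilyloxy)-11-nordrim-7-en-9-one | CC1=CC[C@@H]2C(C)(C)[C@H](O[Si](C)(C)C(C)(C)C)CC[C@@]2(C)C1=O | intermediate
11 | ent-3-(tert-butyldimethylsilyloxy)drima-7,9(11)-diene | CC1=CC[C@@H]2C(C)(C)[C@H](O[Si](C)(C)C(C)(C)C)CC[C@@]2(C)C1=C | intermediate
12 | B-(C11-alkyl)-9-borabicyclo[3.3.1]nonane adduct of 11 (H9 anti to the C10 methyl) | CC1=CC[C@@H]2C(C)(C)[C@H](O[Si](C)(C)C(C)(C)C)CC[C@@]2(C)[C@@H]1CB1C2CCCC1CCC2 | intermediate (not isolated)
13 | ent-3-(tert-butyldimethylsilyloxy)drim-7-en-11-ol (CH2OH syn to the C10 methyl) | CC1=CC[C@@H]2C(C)(C)[C@H](O[Si](C)(C)C(C)(C)C)CC[C@@]2(C)[C@@H]1CO | intermediate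
14 | umbelliferone (7-hydroxycoumarin) | Oc1ccc2ccc(=O)oc2c1 | starting material
15 | 7-[ent-3-(tert-butyldimethylsilyloxy)drim-7-en-11-yloxy]coumarin | CC1=CC[C@@H]2C(C)(C)[C@H](O[Si](C)(C)C(C)(C)C)CC[C@@]2(C)[C@@H]1COc1ccc2ccc(=O)oc2c1 | intermediate
16 | 7-(ent-3-hydroxydrim-7-en-11-yloxy)coumarin | CC1=CC[C@@H]2C(C)(C)[C@H](O)CC[C@@]2(C)[C@@H]1COc1ccc2ccc(=O)oc2c1 | intermediate
17 | 7-{[(1R,4aS,8aR)-2,5,5,8a-tetramethyl-6-oxo-1,4,4a,5,6,7,8,8a-octahydronaphthalen-1-yl]methoxy}-2H-chromen-2-one | CC1=CC[C@@H]2C(C)(C)C(=O)CC[C@@]2(C)[C@@H]1COc1ccc2ccc(=O)oc2c1 | target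

**Step count:** 10 steps in total; longest linear sequence 10 steps, from (S)-carvone.

**Steps most likely to fail**

Step 4 (the step carrying the proposed method). The addition of the tertiary radical to the formyl group is reversible. If β-scission of the alkoxy radical outpaces its reduction, or if the aldehyde is hydrosilylated or acetalised before hydrogen-atom transfer, the radical is simply reduced and ring A does not close. The fallback uses known chemistry and replaces the acceptor by a nitrile, whose iminyl radical does not fragment back. Setting out from 8, iodine in aqueous ammonia/THF should convert the formyl group into 3-[(1R,6R)-1,3-dimethyl-2-oxo-6-(prop-1-en-2-yl)cyclohex-3-en-1-yl]propanenitrile F1. The same Fe(acac)3/PhSiH3/EtOH conditions would then carry out the established hydrogen-atom-transfer cyclisation of an alkene onto a nitrile (6-exo-dig) to give the cyclic ketimine F2. Aqueous HCl on work-up would hydrolyse it to ent-11-nordrim-7-ene-3,9-dione F3. NaBH4 in MeOH/CH2Cl2 at −78 °C should reduce the saturated C3 ketone in preference to the hindered conjugated C9 ketone, by axial hydride delivery, and the route is rejoined at 9.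

Step 2. Displacement at the β-acetal bromide by the hindered tetrasubstituted enolate may be slow, so that elimination of HBr from the electrophile and proton return to the enolate take over. The fallback brings in C1–C3 as a propargyl group and unmasks the aldehyde afterwards. Setting out from 4 (through enolate 6), alkylation with propargyl bromide, a much more reactive electrophile that should enter anti to isopropenyl in the same way, would give 6-methyl-6-(prop-2-yn-1-yl)carvone F4. Hydroboration of the terminal alkyne with dicyclohexylborane (THF, 0 °C), which is faster than reaction at the 1,1-disubstituted alkene or the hindered ketone, would give the (E)-alkenyl(dicyclohexyl)borane F5. Oxidation with NaBO3 in THF/H2O would then deliver the aldehyde, so the route is rejoined at 8 and 7 is bypassed.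

Step 8. Substitution at the β-branched C11 may be slow, and E2 loss of the activated oxygen together with the allylic H9 would lead back toward the 7,9(11)-diene. The fallback reverses the roles so that no leaving group sits on C11. Setting out from 13, a palladium-catalysed C–O cross-coupling of the primary alcohol with purchased 7-bromocoumarin ([(C3H5)PdCl]2, RockPhos, Cs2CO3, toluene, 90 °C; Buchwald–Hartwig-type etherification) would give the aryl ether directly. No new compound is made on the way (F0), and the route is rejoined at 15.

**Further compounds**
F1 | step 4 | 3-[(1R,6R)-1,3-dimethyl-2-oxo-6-(prop-1-en-2-yl)cyclohex-3-en-1-yl]propanenitrile | CC1=CC[C@H](C(C)=C)[C@@](C)(CCC#N)C1=O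
F2 | step 4 | ent-3-imino-11-nordrim-7-en-9-one (cyclic N–H ketimine) | CC1=CC[C@@H]2C(C)(C)C(=N)CC[C@@]2(C)C1=O
F3 | step 4 | ent-11-nordrim-7-ene-3,9-dione | CC1=CC[C@@H]2C(C)(C)C(=O)CC[C@@]2(C)C1=O
F4 | step 2 | 6-methyl-6-(prop-2-yn-1-yl)carvone (propargyl anti to isopropenyl) | CC1=CC[C@H](C(C)=C)[C@@](C)(CC#C)C1=O
F5 | step 2 | (E)-alkenyl(dicyclohexyl)borane derived from F4 | CC1=CC[C@H](C(C)=C)[C@@](C)(C/C=C/B(C2CCCCC2)C2CCCCC2)C1=O
F0 | step 8 | none | none
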